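**Retrosynthetic overview**
- Andavadoic acid ⇒ C3–CH2CO2H bond and the C3 stereocentre: catalyst-controlled addition of a bis-silyl ketene acetal to the 1,2-dioxolan-3-ylium (peroxycarbenium) ion from 3-methoxy-3,5-dimethyl-5-(10-phenyldecyl)-1,2-dioxolane.
- 1,2-Dioxolane ring ⇒ Mn-catalysed aerobic ring expansion of 1,2-dimethyl-2-(10-phenyldecyl)cyclopropanol (O2 inserted into the C1–C2 bond; C5 is formed racemic here).
- Cyclopropanol ⇒ Simmons–Smith cyclopropanation of the tetrasubstituted TMS enol ether from Cu-catalysed 1,4-addition of Ph(CH2)9MgCl to 3-methylbut-3-en-2-one.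
- Ph(CH2)9 chain ⇒ PhMgBr + Br(CH2)6Cl, then + Br(CH2)3Cl (Cu-catalysed couplings).
- Ring order: cyclopropane first, then its expansion to the only ring of the target; C3 is set last by the catalyst, and the correct C5 antipode is obtained as the separable trans diastereomer (at most 50 % of the material).

Assumption: commercial PhMgBr solution counts as a starting material; racemates and stereoisomer mixtures are written without stereodescriptors; the IDPi antipode that gives Si-face attack at C3 is found in a first screen (both antipodes are accessible).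

**Step 1**
Reactants: 1 phenylmagnesium bromide; 2 1-bromo-6-chlorohexane
Product: 3 (6-chlorohexyl)benzene
Conditions: Li2CuCl4 (2 mol%), THF/NMP, 0 °C
Reagents that add atoms: none
Why: Kochi-type Cu-catalysed Grignard–alkyl halide cross-coupling, in which the primary C–Br bond reacts selectively over C–Cl; no stereocentre.

**Step 2**
Reactants: 3 (6-chlorohexyl)benzene; 4 1-bromo-3-chloropropane
Product: 6 (9-chlorononyl)benzene, via (6-phenylhexyl)magnesium chloride 5 (not isolated)
Conditions: Mg, THF, 60 °C; then 4, Li2CuCl4 (2 mol%), THF, −10 °C → rt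
Reagents that add atoms: none
Why: Grignard formation from the primary chloride followed by the same Cu-catalysed sp3–sp3 (Kochi) coupling, again selective for bromide over chloride.

**Step 3**
Reactants: 6 (9-chlorononyl)benzene; 7 3-methylbut-3-en-2-one
Product: 9 trimethyl[(3-methyl-13-phenyltridec-2-en-2-yl)oxy]silane (E/Z mixture), via (9-phenylnonyl)magnesium chloride 8 (not isolated)
Conditions: Mg, THF, 60 °C; then CuBr·SMe2 (5 mol%), TMSCl (2 equiv), 7, THF, −78 °C; Et3N/pentane work-up
Reagents that add atoms: chlorotrimethylsilane, C[Si](C)(C)Cl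
Why: Cu-catalysed, TMSCl-accelerated 1,4-addition of the Grignard reagent to the unhindered 2-substituted enone with regiospecific trapping as the tetrasubstituted silyl enol ether; the E/Z ratio is irrelevant because this carbon later passes through a planar radical.

**Step 4**
Reactants: 9 trimethyl[(3-methyl-13-phenyltridec-2-en-2-yl)oxy]silane
Product: 11 1,2-dimethyl-2-(10-phenyldecyl)cyclopropan-1-ol (racemic diastereomer mixture), via siloxycyclopropane 10 (not isolated)
Conditions: Et2Zn (2 equiv), CH2I2 (4 equiv), Et2O, 0 °C → rt; then K2CO3 (cat.), MeOH, 0 °C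
Reagents that add atoms: diiodomethane, ICI
Why: Furukawa–Simmons–Smith cyclopropanation of the electron-rich silyl enol ether (stereospecific syn addition, mixture acceptable) followed by mild methanolysis of the TMS ether to the free cyclopropanol.

**Step 5**
Reactants: 11 1,2-dimethyl-2-(10-phenyldecyl)cyclopropan-1-ol
Product: 14 3-methoxy-3,5-dimethyl-5-(10-phenyldecyl)-1,2-dioxolane (racemic at C5; both C3 epimers), via hydroperoxy ketone 12 (not isolated), via dioxolanol 13 (not isolated)
Conditions: Mn(acac)3 (2 mol%), O2 (1 atm), PhH, rt; then PPTS (10 mol%), MeOH, rt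
Reagents that add atoms: dioxygen, O=O; methanol, CO
Why: Mn(III)-catalysed aerobic ring expansion of a cyclopropanol (Kulinkovich-type radical oxygenation): β-scission of the Mn-bound cyclopropyloxy unit opens the more substituted C1–C2 bond to the tertiary β-keto radical, which captures O2 and closes onto the ketone to the 1,2-dioxolan-3-ol (three- to five-membered ring, C5 formed racemic); acid-catalysed exchange with MeOH then gives the methyl peroxyketal.

**Step 6**
Reactants: 15 trimethylsilyl acetate
Product: 17 1,1-bis(trimethylsilyloxy)ethene, via lithium enolate 16 (not isolated)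
Conditions: LDA (commercial, 1.05 equiv), THF, −78 °C; TMSCl, −78 °C → rt; distillation
Reagents that add atoms: chlorotrimethylsilane, C[Si](C)(C)Cl
Why: Ainsworth-type enolisation and O-silylation of a silyl ester gives the bis-silyl ketene acetal; no stereocentre.

**Step 7**
Reactants: 14 3-methoxy-3,5-dimethyl-5-(10-phenyldecyl)-1,2-dioxolane; 17 1,1-bis(trimethylsilyloxy)ethene
Product: 20 andavadoic acid [2-[(3R,5S)-3,5-dimethyl-5-(10-phenyldecyl)-1,2-dioxolan-3-yl]acetic acid], via dioxolanylium ion pair 18 (not isolated), via trimethylsilyl ester 19 (not isolated)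
Conditions: 17 (2.0 equiv), (S,S)-IDPi (3 mol%), PhMe, −78 °C; aq. citric acid work-up; SiO2 (removal of the 3R,5R isomer)
Reagents that add atoms: none
Why: Proposed new method: asymmetric counter-anion-directed (silylium–IDPi) Mukaiyama-type substitution of a ketone-derived cyclic peroxyketal — the silylated, confined BINOL-derived imidodiphosphorimidate abstracts methoxide to give a contact ion pair of the planar 1,2-dioxolan-3-ylium ion with the chiral anion, which blocks the Re face so that the ketene acetal adds to the Si face of C3 (priorities O2 > C4 > CH3) for both C5 antipodes, because the remote CH3/CH2R pair at C5 exerts almost no bias; the 5S half therefore gives the 3R,5S product (CH2CO2H anti to the long chain) and the 5R half the separable 3R,5R diastereomer, and the silyl ester hydrolyses on work-up; the closest known reactions are IDPi-catalysed additions of silyl nucleophiles to cyclic aliphatic oxocarbenium ions from lactol acetates and achiral Lewis-acid-mediated additions of silyl ketene acetals to 3-alkoxy-1,2-dioxolanes.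

**Compound list**
1 | phenylmagnesium bromide | Br[Mg]c1ccccc1 | starting material
2 | 1-bromo-6-chlorohexane | ClCCCCCCBr | starting material
3 | (6-chlorohexyl)benzene | ClCCCCCCc1ccccc1 | intermediate
4 | 1-bromo-3-chloropropane | ClCCCBr | starting material
5 | (6-phenylhexyl)magnesium chloride | Cl[Mg]CCCCCCc1ccccc1 | intermediate
6 | (9-chlorononyl)benzene | ClCCCCCCCCCc1ccccc1 | intermediate
7 | 3-methylbut-3-en-2-one | CC(=O)C(C)=C | starting material
8 | (9-phenylnonyl)magnesium chloride | Cl[Mg]CCCCCCCCCc1ccccc1 | intermediate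
9 | trimethyl[(3-methyl-13-phenyltridec-2-en-2-yl)oxy]silane (E/Z mixture) | CC(O[Si](C)(C)C)=C(C)CCCCCCCCCCc1ccccc1 | intermediate
10 | trimethyl{[1,2-dimethyl-2-(10-phenyldecyl)cyclopropyl]oxy}silane (racemic diastereomer mixture) | CC1(O[Si](C)(C)C)CC1(C)CCCCCCCCCCc1ccccc1 | intermediate
11 | 1,2-dimethyl-2-(10-phenyldecyl)cyclopropan-1-ol (racemic diastereomer mixture) | CC1(O)CC1(C)CCCCCCCCCCc1ccccc1 | intermediate
12 | 4-hydroperoxy-4-methyl-14-phenyltetradecan-2-one (racemic) | CC(=O)CC(C)(OO)CCCCCCCCCCc1ccccc1 | intermediate
13 | 3,5-dimethyl-5-(10-phenyldecyl)-1,2-dioxolan-3-ol (racemic at C5; C3 epimers) | CC1(O)CC(C)(CCCCCCCCCCc2ccccc2)OO1 | intermediate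
14 | 3-methoxy-3,5-dimethyl-5-(10-phenyldecyl)-1,2-dioxolane (racemic at C5; C3 epimers) | COC1(C)CC(C)(CCCCCCCCCCc2ccccc2)OO1 | intermediate
15 | trimethylsilyl acetate | CC(=O)O[Si](C)(C)C | starting material
16 | lithium 1-(trimethylsilyloxy)ethenolate | [Li+].[O-]C(=C)O[Si](C)(C)C | intermediate
17 | 1,1-bis(trimethylsilyloxy)ethene | C=C(O[Si](C)(C)C)O[Si](C)(C)C | intermediate
18 | 3,5-dimethyl-5-(10-phenyldecyl)-1,2-dioxolan-3-ylium, ion pair with the IDPi anion (racemic at C5) | CC1=[O+]OC(C)(CCCCCCCCCCc2ccccc2)C1 | intermediate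
19 | trimethylsilyl 2-[(3R,5S)-3,5-dimethyl-5-(10-phenyldecyl)-1,2-dioxolan-3-yl]acetate | C[C@]1(CCCCCCCCCCc2ccccc2)C[C@](C)(CC(=O)O[Si](C)(C)C)OO1 | intermediate
20 | andavadoic acid, 2-[(3R,5S)-3,5-dimethyl-5-(10-phenyldecyl)-1,2-dioxolan-3-yl]acetic acid | C[C@]1(CCCCCCCCCCc2ccccc2)C[C@](C)(CC(=O)O)OO1 | target

**Totals and risks**
Total step count: 7. Longest linear sequence: 6 (steps 1–5 and 7; step 6 prepares the nucleophile).

Most likely to fail, first: step 7, the proposed new reaction. The peroxycarbenium ion may fragment (Criegee/Hock-type O–O cleavage) or lose a proton. Facial control at a fully substituted cation may be too low. Even at its best, half of the material ends as the 3R,5R isomer. The fallback uses known chemistry and sets out from 14 (with 17). An achiral Lewis acid (TMSOTf or TiCl4, CH2Cl2, −78 °C) gives the racemic trans trimethylsilyl ester F1 together with its cis isomer. Aqueous work-up and chromatography give the racemic trans acid F2. DCC/DMAP coupling with (S)-4-benzyl-1,3-oxazolidin-2-one gives two diastereomeric imides, from which the (S)-4-benzyl-3-{2-[(3R,5S)-3,5-dimethyl-5-(10-phenyldecyl)-1,2-dioxolan-3-yl]acetyl}oxazolidin-2-one F3 is isolated by chromatography. LiOH/H2O2 (THF/H2O, 0 °C) cleaves the auxiliary, and the route is rejoined at 20.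

Second: step 5, the aerobic ring expansion. Risks are metal- or base-induced collapse of the hydroperoxy ketone to the epoxy ketone or 1,3-diketone, and partial cleavage of the less substituted cyclopropane bond. The fallback sets out from 11 and replaces radical O2 capture by a polar two-stage sequence. FeCl3 in DMF (Ito–Saegusa oxidative ring opening) gives 4-chloro-4-methyl-14-phenyltetradecan-2-one F4. Silver-assisted perhydrolysis (AgOTf, anhydrous H2O2 in Et2O, 0 °C) of the tertiary chloride then gives 12, where the route is rejoined; 12 closes to 13 and is ketalised to 14 as in step 5.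

Third: step 3, the conjugate addition with silyl trapping. Risks are polymerisation of the enone, 1,2-addition, and loss of the labile enol ether. The fallback sets out from 3 via its Grignard reagent 5 and builds the ketone by enolate alkylation. Cu-catalysed coupling of 5 with 1-bromo-4-chlorobutane gives (10-chlorodecyl)benzene F5. NaI in acetone gives (10-iododecyl)benzene F6. C-alkylation of 3-methylpentane-2,4-dione (K2CO3, acetone) gives 3-methyl-3-(10-phenyldecyl)pentane-2,4-dione F7. Retro-Claisen deacetylation (NaOEt, EtOH) gives 3-methyl-13-phenyltridecan-2-one F8. Thermodynamic silylation (TMSCl, NaI, Et3N, MeCN) then rejoins the route at 9.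

**Further compounds**
F1 | step 7 | rac-trimethylsilyl 2-[(3R*,5S*)-3,5-dimethyl-5-(10-phenyldecyl)-1,2-dioxolan-3-yl]acetate (racemic, relative configuration shown) | C[C@]1(CCCCCCCCCCc2ccccc2)C[C@](C)(CC(=O)O[Si](C)(C)C)OO1
F2 | step 7 | rac-2-[(3R*,5S*)-3,5-dimethyl-5-(10-phenyldecyl)-1,2-dioxolan-3-yl]acetic acid (racemic, relative configuration shown) | C[C@]1(CCCCCCCCCCc2ccccc2)C[C@](C)(CC(=O)O)OO1
F3 | step 7 | (S)-4-benzyl-3-{2-[(3R,5S)-3,5-dimethyl-5-(10-phenyldecyl)-1,2-dioxolan-3-yl]acetyl}-1,3-oxazolidin-2-one | C[C@]1(CCCCCCCCCCc2ccccc2)C[C@](C)(CC(=O)N3[C@@H](Cc4ccccc4)COC3=O)OO1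
F4 | step 5 | 4-chloro-4-methyl-14-phenyltetradecan-2-one (racemic) | CC(=O)CC(C)(Cl)CCCCCCCCCCc1ccccc1
F5 | step 3 | (10-chlorodecyl)benzene | ClCCCCCCCCCCc1ccccc1
F6 | step 3 | (10-iododecyl)benzene | ICCCCCCCCCCc1ccccc1
F7 | step 3 | 3-methyl-3-(10-phenyldecyl)pentane-2,4-dione | CC(=O)C(C)(CCCCCCCCCCc1ccccc1)C(C)=O
F8 | step 3 | 3-methyl-13-phenyltridecan-2-one (racemic) | CC(=O)C(C)CCCCCCCCCCc1ccccc1
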